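**Retrosynthetic overview**

- The last ring formed is the ten-membered carbocycle (nine-membered oxacycle), closed by ring-closing metathesis that makes the (Z)-C4=C5 bond of a furanone diene.
- The 3(2H)-furanone comes from a γ-hydroxy ynone by gold-catalysed hydration–cyclodehydration; the ynone comes from an acyl Sonogashira coupling (C2–C3) with 2-(acetoxymethyl)acryloyl chloride.
- Key disconnection C7–C8: the aldehyde carbon of (3R)-3-hydroxy-3-methylpent-4-ynal reacts as a nucleophilic acyl (acyl anion equivalent) at the β-carbon of (5R)-3-(bromomethyl)-5-vinylbutenolide. Loss of bromide unveils the α-methylene lactone, and the C8 ketone is reduced in the same pot under direction of the C10 hydroxyl.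
- The aldehyde comes from Sharpless epoxidation and reductive opening of (E)-3-methylpent-2-en-4-yn-1-ol (sets C10). The butenolide comes from asymmetric alkynylation of acrolein (sets C6), trans-hydroalumination/iodination and carbonylative lactonisation.
- Ring order: γ-lactone (as butenolide) → 3(2H)-furanone → macrocycle.

Assumption: (S,S)-ProPhenol is taken to give the R carbinol in step 4 (otherwise its enantiomer is used); locants C1–C15 in the text are the germacrane positions of the target.

**Route**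

Step 1
Reactants: 1 (E)-3-methylpent-2-en-4-yn-1-ol
Product: 2 [(2S,3S)-3-ethynyl-3-methyloxiran-2-yl]methanol
Conditions: Ti(OiPr)4 (5 mol%), L-(+)-diethyl tartrate (6 mol%), tBuOOH, 4 Å sieves, CH2Cl2, −20 °C
Reagents that add atoms: tert-butyl hydroperoxide, CC(C)(C)OO
Why: Katsuki–Sharpless asymmetric epoxidation of an (E)-allylic alcohol, where L-(+)-tartrate delivers oxygen to the face that gives the (2S,3S)-epoxide (the same sense as with geraniol) and thereby fixes the future C10.

Step 2
Reactants: 2 [(2S,3S)-3-ethynyl-3-methyloxiran-2-yl]methanol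
Product: 3 (3R)-3-methylpent-4-yne-1,3-diol
Conditions: NaAlH2(OCH2CH2OCH3)2 (1.6 equiv), THF, −20 to 0 °C; aq. potassium sodium tartrate
Reagents that add atoms: none
Why: Hydroxyl-directed reductive opening of a 2,3-epoxy alcohol delivers hydride intramolecularly to C2 and leaves the tertiary C–O bond untouched, giving the 1,3-diol, while the low temperature avoids hydroalumination of the ethynyl carbinol.

Step 3
Reactants: 3 (3R)-3-methylpent-4-yne-1,3-diol
Product: 4 (3R)-3-hydroxy-3-methylpent-4-ynal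
Conditions: TEMPO (10 mol%), PhI(OAc)2, CH2Cl2, rt; used as a crude solution
Reagents that add atoms: none
Why: The oxoammonium (TEMPO/PhI(OAc)2) oxidation is selective for the primary alcohol, the tertiary alcohol cannot be oxidised, and the neutral conditions avoid dehydration or retro-aldol cleavage of the β-hydroxy aldehyde.

Step 4
Reactants: 5 acrolein; 6 tert-butyldimethyl(prop-2-yn-1-yloxy)silane
Product: 8 (3R)-6-(tert-butyldimethylsilyloxy)hex-1-en-4-yn-3-ol, via alkynyl(methyl)zinc 7 (not isolated)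
Conditions: Me2Zn (3 equiv), (S,S)-ProPhenol (10 mol%), Ph3PO (20 mol%), toluene, 0 °C; aq. NH4Cl
Reagents that add atoms: dimethylzinc, C[Zn]C
Why: Zinc–ProPhenol-catalysed enantioselective alkynylation of an α,β-unsaturated aldehyde, in which the ligand-bound zinc alkynylide adds 1,2 to one face of acrolein and sets C6.

Step 5
Reactants: 8 (3R)-6-(tert-butyldimethylsilyloxy)hex-1-en-4-yn-3-ol
Product: 10 (3R,4Z)-6-(tert-butyldimethylsilyloxy)-5-iodohexa-1,4-dien-3-ol, via alkenylalanate 9 (not isolated)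
Conditions: NaAlH2(OCH2CH2OCH3)2 (1.5 equiv), THF, 0 °C; then I2, −78 to 0 °C
Reagents that add atoms: sodium bis(2-methoxyethoxy)aluminium dihydride, [Na+].[AlH2-](OCCOC)OCCOC; iodine, II
Why: Alkoxide-directed trans-hydroalumination of the propargylic alcohol puts aluminium on the distal alkyne carbon in a five-membered oxa-aluminacycle, and iodinolysis with retention gives the (Z)-iodoalkene without touching the carbinol centre.

Step 6
Reactants: 10 (3R,4Z)-6-(tert-butyldimethylsilyloxy)-5-iodohexa-1,4-dien-3-ol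
Product: 11 (5R)-3-[(tert-butyldimethylsilyloxy)methyl]-5-vinylfuran-2(5H)-one
Conditions: PdCl2(PPh3)2 (5 mol%), CO (1 atm), K2CO3, THF, rt
Reagents that add atoms: carbon monoxide, [C-]#[O+]
Why: Palladium-catalysed carbonylative lactonisation, in which zerovalent palladium inserts into the vinyl iodide, CO inserts, and the cis-disposed hydroxyl captures the acylpalladium to close the butenolide; the weak heterogeneous base spares the acidic γ-hydrogen.

Step 7
Reactants: 11 (5R)-3-[(tert-butyldimethylsilyloxy)methyl]-5-vinylfuran-2(5H)-one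
Product: 12 (5R)-3-(bromomethyl)-5-vinylfuran-2(5H)-one
Conditions: Ph3PBr2, CH2Cl2, 0 °C to rt
Reagents that add atoms: dibromotriphenylphosphorane, BrP(Br)(c1ccccc1)(c1ccccc1)c1ccccc1
Why: Ph3PBr2 converts a primary allylic silyl ether directly into the bromide (silyl transfer to bromide, then SN2 on the alkoxyphosphonium) and leaves the butenolide and its stereocentre untouched.

Step 8
Reactants: 4 (3R)-3-hydroxy-3-methylpent-4-ynal; 12 (5R)-3-(bromomethyl)-5-vinylfuran-2(5H)-one
Product: 14 (4R,5R)-4-[(1S,3R)-1,3-dihydroxy-3-methylpent-4-yn-1-yl]-3-methylidene-5-vinyloxolan-2-one, via keto lactone 13 (not isolated)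
Conditions: (Bu4N)4W10O32 (2 mol%), NaHCO3, MeCN, 390 nm LED, rt, 4 in excess (2.5 equiv); then AcOH, Me4NBH(OAc)3, −30 °C
Reagents that add atoms: none
Why: Proposed new method: photoexcited decatungstate abstracts the formyl hydrogen of 4 to give a nucleophilic acyl radical (an acyl anion equivalent) that adds to the electrophilic β-carbon C7 of 12 anti to the vinyl group (C7 also remains epimerisable to the trans lactone), the α-lactone radical then expels the allylic bromine atom to unveil the exocyclic methylene (closest known reactions: decatungstate-photocatalysed hydroacylation of electron-poor alkenes and radical addition–fragmentation allylation with 2-(bromomethyl)acrylates), and the β-hydroxy ketone 13 is reduced in the same pot by internal hydride delivery from the C10 alkoxyborohydride (Evans–Saksena reduction) through a chair transition state with the methyl group equatorial and the slim ethynyl group axial, which gives the 8S alcohol.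

Step 9
Reactants: 14 (4R,5R)-4-[(1S,3R)-1,3-dihydroxy-3-methylpent-4-yn-1-yl]-3-methylidene-5-vinyloxolan-2-one; 15 angelic acid
Product: 17 (1S,3R)-3-hydroxy-3-methyl-1-[(2R,3R)-4-methylidene-5-oxo-2-vinyloxolan-3-yl]pent-4-yn-1-yl (Z)-2-methylbut-2-enoate, via mixed anhydride 16 (not isolated)
Conditions: 15, 2,4,6-Cl3C6H2COCl, Et3N, toluene, rt; then 14, 75 °C
Reagents that add atoms: 2,4,6-trichlorobenzoyl chloride, O=C(Cl)c1c(Cl)cc(Cl)cc1Cl
Why: Yamaguchi-type mixed-anhydride esterification, in which the shielded aroyl carbonyl directs the secondary C8 hydroxyl onto the angeloyl carbonyl, the tertiary propargylic alcohol does not react, and the absence of a nucleophilic catalyst keeps the (Z)-geometry of the angelate.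

Step 10
Reactants: 18 2-(bromomethyl)acrylic acid
Product: 19 2-(acetoxymethyl)acrylic acid
Conditions: NaOAc, AcOH, 80 °C
Reagents that add atoms: sodium acetate, CC(=O)[O-].[Na+]
Why: Acetate displaces the activated allylic bromide (SN2 and SN2′ give the same product) while the carboxylic acid stays protonated in acetic acid and cannot self-alkylate.

Step 11
Reactants: 17 (1S,3R)-3-hydroxy-3-methyl-1-[(2R,3R)-4-methylidene-5-oxo-2-vinyloxolan-3-yl]pent-4-yn-1-yl (Z)-2-methylbut-2-enoate; 19 2-(acetoxymethyl)acrylic acid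
Product: 21 (1S,3R)-7-(acetoxymethyl)-3-hydroxy-3-methyl-1-[(2R,3R)-4-methylidene-5-oxo-2-vinyloxolan-3-yl]-6-oxooct-7-en-4-yn-1-yl (Z)-2-methylbut-2-enoate, via acid chloride 20 (not isolated)
Conditions: 19, (COCl)2, cat. DMF, CH2Cl2, 0 °C to rt, evaporate; then 17, PdCl2(PPh3)2 (2 mol%), CuI (4 mol%), Et3N, THF, rt
Reagents that add atoms: oxalyl chloride, O=C(Cl)C(=O)Cl
Why: Acyl Sonogashira coupling, in which the copper acetylide of the terminal alkyne transmetalates to the acylpalladium formed from 20, under mild amine conditions that tolerate the α-methylene lactone, both esters and the hindered tertiary alcohol.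

Step 12
Reactants: 21 (1S,3R)-7-(acetoxymethyl)-3-hydroxy-3-methyl-1-[(2R,3R)-4-methylidene-5-oxo-2-vinyloxolan-3-yl]-6-oxooct-7-en-4-yn-1-yl (Z)-2-methylbut-2-enoate
Product: 23 (1S)-2-[(2R)-5-(3-acetoxyprop-1-en-2-yl)-2-methyl-3-oxo-2,3-dihydrofuran-2-yl]-1-[(2R,3R)-4-methylidene-5-oxo-2-vinyloxolan-3-yl]ethyl (Z)-2-methylbut-2-enoate, via hydroxy diketone 22 (not isolated)
Conditions: (4-CF3C6H4)3PAuCl (5 mol%), AgOSO2CF3 (5 mol%), H2O (2 equiv), toluene, rt
Reagents that add atoms: water, O
Why: Gold-catalysed hydration–cyclodehydration of a γ-hydroxy alkynone, in which the π-acid activates the alkyne for addition of water at C1 and the resulting α′-hydroxy 1,3-diketone closes through the C10 hydroxyl onto C3 and loses water to give the 3(2H)-furanone without touching C10.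

Step 13
Reactants: 23 (1S)-2-[(2R)-5-(3-acetoxyprop-1-en-2-yl)-2-methyl-3-oxo-2,3-dihydrofuran-2-yl]-1-[(2R,3R)-4-methylidene-5-oxo-2-vinyloxolan-3-yl]ethyl (Z)-2-methylbut-2-enoate
Product: 24 CNP0122132.1
Conditions: second-generation Hoveyda–Grubbs catalyst (10 mol%), toluene (1 mM), 100 °C
Reagents that add atoms: none
Why: Ring-closing metathesis, in which the ruthenium carbene loads on the C6 vinyl group and closes onto the 1,1-disubstituted alkene, the nine-membered oxacycle can hold only the (Z)-alkene, and the electron-poor exocyclic methylene and the trisubstituted angelate alkene stay out (closures of this kind are known for related 5-alkenyl-3(2H)-furanones).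

**Compound list**

1 | (E)-3-methylpent-2-en-4-yn-1-ol | C#C/C(C)=C/CO | starting material
2 | [(2S,3S)-3-ethynyl-3-methyloxiran-2-yl]methanol | OC[C@@H]1O[C@@]1(C)C#C | intermediate
3 | (3R)-3-methylpent-4-yne-1,3-diol | OCC[C@@](C)(O)C#C | intermediate
4 | (3R)-3-hydroxy-3-methylpent-4-ynal | O=CC[C@@](C)(O)C#C | intermediate
5 | acrolein | C=CC=O | starting material
6 | tert-butyldimethyl(prop-2-yn-1-yloxy)silane | C#CCO[Si](C)(C)C(C)(C)C | starting material
7 | methyl[3-(tert-butyldimethylsilyloxy)prop-1-yn-1-yl]zinc | C[Zn]C#CCO[Si](C)(C)C(C)(C)C | intermediate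
8 | (3R)-6-(tert-butyldimethylsilyloxy)hex-1-en-4-yn-3-ol | C=C[C@@H](O)C#CCO[Si](C)(C)C(C)(C)C | intermediate
9 | sodium (5R)-3-[(tert-butyldimethylsilyloxy)methyl]-2,2-bis(2-methoxyethoxy)-5-vinyl-2,5-dihydro-1,2-oxaluminol-2-uide | C=C[C@H]1O[Al-](OCCOC)(OCCOC)C(CO[Si](C)(C)C(C)(C)C)=C1.[Na+] | intermediate
10 | (3R,4Z)-6-(tert-butyldimethylsilyloxy)-5-iodohexa-1,4-dien-3-ol | C=C[C@@H](O)/C=C(\I)CO[Si](C)(C)C(C)(C)C | intermediate
11 | (5R)-3-[(tert-butyldimethylsilyloxy)methyl]-5-vinylfuran-2(5H)-one | O=C1O[C@H](C=C)C=C1CO[Si](C)(C)C(C)(C)C | intermediate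
12 | (5R)-3-(bromomethyl)-5-vinylfuran-2(5H)-one | O=C1O[C@H](C=C)C=C1CBr | intermediate
13 | (4S,5R)-4-[(3R)-3-hydroxy-3-methylpent-4-ynoyl]-3-methylidene-5-vinyloxolan-2-one | C=C1C(=O)O[C@H](C=C)[C@H]1C(=O)C[C@@](C)(O)C#C | intermediate
14 | (4R,5R)-4-[(1S,3R)-1,3-dihydroxy-3-methylpent-4-yn-1-yl]-3-methylidene-5-vinyloxolan-2-one | C=C1C(=O)O[C@H](C=C)[C@H]1[C@@H](O)C[C@@](C)(O)C#C | intermediate
15 | angelic acid [(Z)-2-methylbut-2-enoic acid] | C/C=C(/C)C(=O)O | starting material
16 | (Z)-2-methylbut-2-enoic 2,4,6-trichlorobenzoic anhydride | C/C=C(/C)C(=O)OC(=O)c1c(Cl)cc(Cl)cc1Cl | intermediate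
17 | (1S,3R)-3-hydroxy-3-methyl-1-[(2R,3R)-4-methylidene-5-oxo-2-vinyloxolan-3-yl]pent-4-yn-1-yl (Z)-2-methylbut-2-enoate | C=C1C(=O)O[C@H](C=C)[C@H]1[C@@H](OC(=O)/C(C)=C\C)C[C@@](C)(O)C#C | intermediate
18 | 2-(bromomethyl)acrylic acid | C=C(CBr)C(=O)O | starting material
19 | 2-(acetoxymethyl)acrylic acid | C=C(COC(C)=O)C(=O)O | intermediate
20 | 2-(acetoxymethyl)acryloyl chloride | C=C(COC(C)=O)C(=O)Cl | intermediate
21 | (1S,3R)-7-(acetoxymethyl)-3-hydroxy-3-methyl-1-[(2R,3R)-4-methylidene-5-oxo-2-vinyloxolan-3-yl]-6-oxooct-7-en-4-yn-1-yl (Z)-2-methylbut-2-enoate | C=C1C(=O)O[C@H](C=C)[C@H]1[C@@H](OC(=O)/C(C)=C\C)C[C@@](C)(O)C#CC(=O)C(=C)COC(C)=O | intermediate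
22 | (1S,3R)-7-(acetoxymethyl)-3-hydroxy-3-methyl-1-[(2R,3R)-4-methylidene-5-oxo-2-vinyloxolan-3-yl]-4,6-dioxooct-7-en-1-yl (Z)-2-methylbut-2-enoate | C=C1C(=O)O[C@H](C=C)[C@H]1[C@@H](OC(=O)/C(C)=C\C)C[C@@](C)(O)C(=O)CC(=O)C(=C)COC(C)=O | intermediate
23 | (1S)-2-[(2R)-5-(3-acetoxyprop-1-en-2-yl)-2-methyl-3-oxo-2,3-dihydrofuran-2-yl]-1-[(2R,3R)-4-methylidene-5-oxo-2-vinyloxolan-3-yl]ethyl (Z)-2-methylbut-2-enoate | C=C1C(=O)O[C@H](C=C)[C@H]1[C@@H](OC(=O)/C(C)=C\C)C[C@@]1(C)OC(C(=C)COC(C)=O)=CC1=O | intermediate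
24 | CNP0122132.1: (4Z,6R,7R,8S,10R)-15-acetoxy-8-[(Z)-2-methylbut-2-enoyloxy]-1-oxo-3,10-epoxygermacra-2,4,11(13)-trien-12,6-olide | C=C1C(=O)O[C@@H]2/C=C(/COC(C)=O)C3=CC(=O)[C@@](C)(C[C@H](OC(=O)/C(C)=C\C)[C@@H]12)O3 | target

**Step count and risks**

Total step count: 13. Longest linear sequence: 9 steps (steps 4, 5, 6, 7, 8, 9, 11, 12, 13).

The three steps most likely to fail:

Step 8 (acyl-radical coupling with one-pot directed reduction). The risks are competing hydrogen abstraction at C6 of 12, isomerisation of the β-keto methylene lactone 13, and modest selectivity in the reduction. The fallback inverts the polarity of the union: 12 is stirred with zinc dust and 4 in THF/saturated aqueous NH4Cl at 0 °C. The (E)-configured cyclic allylzinc then adds through C7 by a chair transition state, anti to the vinyl group, and gives the 7,8-anti alcohol directly. It sets out from 4 and 12 and comes back to the route at 14; it makes no further compound (entry F0).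

Step 9 (angeloylation). The risks are slow acylation of the hindered C8 alcohol, migration of the lactone to the C8 oxygen under base, and Z-to-E isomerisation of the angelate. The fallback forms the ester by SN2 with inversion instead of acyl transfer. Keto lactone 13 is generated as in step 8 but reduced with Et2BOMe/NaBH4 (THF/MeOH, −78 °C), where external hydride onto the boron chelate should give the C8 epimer, (4R,5R)-4-[(1R,3R)-1,3-dihydroxy-3-methylpent-4-yn-1-yl]-3-methylidene-5-vinyloxolan-2-one F1. Mitsunobu coupling of the epimeric diol F1 with angelic acid 15 (PPh3, DIAD, toluene, 0 °C) then inverts C8. It sets out from 13 and comes back to the route at 17.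

Step 13 (ring-closing metathesis). The risks are ring strain and a slow reaction at the 1,1-disubstituted alkene, which carries an allylic acetate that can chelate ruthenium. The fallback closes the ring on the isopropenyl analogue and introduces the C15 oxygen last. Alkyne 17 is coupled with methacryloyl chloride as in step 11 to give the methyl ynone F2. Gold-catalysed hydration–cyclisation as in step 12, through the hydroxy diketone F3, gives the isopropenyl furanone F4. Ring-closing metathesis gives the 15-deoxy macrocycle F5. Allylic oxidation of the C15 methyl (SeO2, tBuOOH, CH2Cl2) gives the 15-hydroxy macrocycle F6, and Ac2O/pyridine gives the target. It sets out from 17 and comes back to the route at 24.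

**Further compounds**

F0 | step 8 | none | none
F1 | step 9 | (4R,5R)-4-[(1R,3R)-1,3-dihydroxy-3-methylpent-4-yn-1-yl]-3-methylidene-5-vinyloxolan-2-one | C=C1C(=O)O[C@H](C=C)[C@H]1[C@H](O)C[C@@](C)(O)C#C
F2 | step 13 | (1S,3R)-3-hydroxy-3,7-dimethyl-1-[(2R,3R)-4-methylidene-5-oxo-2-vinyloxolan-3-yl]-6-oxooct-7-en-4-yn-1-yl (Z)-2-methylbut-2-enoate | C=C1C(=O)O[C@H](C=C)[C@H]1[C@@H](OC(=O)/C(C)=C\C)C[C@@](C)(O)C#CC(=O)C(C)=C
F3 | step 13 | (1S,3R)-3-hydroxy-3,7-dimethyl-1-[(2R,3R)-4-methylidene-5-oxo-2-vinyloxolan-3-yl]-4,6-dioxooct-7-en-1-yl (Z)-2-methylbut-2-enoate | C=C1C(=O)O[C@H](C=C)[C@H]1[C@@H](OC(=O)/C(C)=C\C)C[C@@](C)(O)C(=O)CC(=O)C(C)=C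
F4 | step 13 | (1S)-2-[(2R)-2-methyl-3-oxo-5-(prop-1-en-2-yl)-2,3-dihydrofuran-2-yl]-1-[(2R,3R)-4-methylidene-5-oxo-2-vinyloxolan-3-yl]ethyl (Z)-2-methylbut-2-enoate | C=C1C(=O)O[C@H](C=C)[C@H]1[C@@H](OC(=O)/C(C)=C\C)C[C@@]1(C)OC(C(C)=C)=CC1=O
F5 | step 13 | (4Z,6R,7R,8S,10R)-8-[(Z)-2-methylbut-2-enoyloxy]-1-oxo-3,10-epoxygermacra-2,4,11(13)-trien-12,6-olide | C=C1C(=O)O[C@@H]2/C=C(/C)C3=CC(=O)[C@@](C)(C[C@H](OC(=O)/C(C)=C\C)[C@@H]12)O3
F6 | step 13 | (4Z,6R,7R,8S,10R)-15-hydroxy-8-[(Z)-2-methylbut-2-enoyloxy]-1-oxo-3,10-epoxygermacra-2,4,11(13)-trien-12,6-olide | C=C1C(=O)O[C@@H]2/C=C(/CO)C3=CC(=O)[C@@](C)(C[C@H](OC(=O)/C(C)=C\C)[C@@H]12)O3
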